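I follow the homo dimer.

    starting material + partner ⇌ target (K1 = 85 L mol⁻¹, k1 = 0.0022 L mol⁻¹ s⁻¹, Ea1 = 64.0 kJ mol⁻¹, ΔH1 = −4.00 kJ mol⁻¹)
    second substrate + partner → second product (k2 = 7.8 × 10⁻⁴ L mol⁻¹ s⁻¹, Ea2 = 77.0 kJ mol⁻¹)
    third substrate + partner → third product (k3 = 0.0017 L mol⁻¹ s⁻¹, Ea3 = 64.0 kJ mol⁻¹)
    2 starting material → homo dimer (k4 = 4.6 × 10⁻⁵ L mol⁻¹ s⁻¹, Ea4 = 75.0 kJ mol⁻¹)
    gas ⇌ partner, rate k5*(csat - [partner]) (k5 = 5.1 × 10⁻⁴ s⁻¹, csat = 24 mM)
    (constants at 25 °C)

all flasks: second substrate 2.20 M; gas 24 mM (held); time 15 h

| charge | starting material | third substrate | temperature | remark |
|---|---|---|---|---|
| dawn | 0.44 M | 0.440 M (fed, over 10 h) | 25 °C | all else is in the flask from the start; the feed brings no volume worth counting |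
| dusk | 0.44 M (fed, over 10 h) | 0.440 M | 25 °C | all else is in the flask from the start; the feed brings no volume worth counting |
| noon | 0.44 M | 0.440 M |  | everything together at the start at 5 °C, warmed to 25 °C at 10 h |
| midnight | 0.44 M | 0.440 M (fed, over 10 h) |  | the addition at 5 °C, then warmed to 25 °C; the feed brings no volume worth counting |

1. the flask with the highest amount of homo dimer, in percent of the starting material charged ("all alike" if they lie within 1.5 percentage points) (dawn / dusk / noon / midnight / all alike)
2. final homo dimer, as a percentage of the starting material charged, in dawn
3. final homo dimer, as a percentage of the starting material charged, in dusk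
4. final homo dimer, as a percentage of the starting material charged, in noon
5. final homo dimer, as a percentage of the starting material charged, in midnight

- a species is counted by the starting material in it: one homo dimer counts as two
- a doubled species enters its step squared and goes two at a time
- at the start none of partner is dissolved
- all constants are for 25 °C and move with temperature by the activation energies and enthalpies

- Dawn and dusk look nearly the same: they differ in which charge runs in over 10 h, so I reckon that pair by hand.
- Partner comes in from the gas and goes to second and third substrate with a half-life near 0.0741 h, far shorter than 15 h, so I hold it steady at inflow over total loss.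
- In dawn I take third substrate at half its charge, as a steady feed averages, which gives partner 4.71 mM; in dusk, with the whole charge present, it gives 4.12 mM.
- I treat the first step as at equilibrium, so target over starting material equals the equilibrium constant times partner. In dawn this gives 71.4% for the free share, the unbound fraction of starting material plus target, one over one plus that product; in dusk it gives 74.1%.
- Homo dimer forms in pairs from free starting material, so the pool of starting material plus target falls second-order, at twice the dimer constant times the free share squared times the pool squared.
- Integrated for dawn, this puts homo dimer at 52.7% of the charge.
- In dusk I let the pool climb against that loss under the steady feed, as a hyperbolic tangent, and my reckoning puts it at 0.351 M when the feed ends. Its later fall, reckoned the same way, puts homo dimer at 39.5%.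
- In my reckoning dusk ends lower than dawn, though its free share is larger, because its starting material has on average 10.0 h in the flask against 15 h in dawn.
- The forecast names dawn, with 60% there, 47% in dusk, 38% in noon and 37% in midnight, on the ground that “dimer is highest with all the starting material present warm from the start and lower when it is fed slowly”.
- My two figures lie lower than the forecast's, though my gap between the flasks is 13 percentage points and the forecast's is 13 points.
- The simulation gives dawn as highest: 59.6% in dawn, 46.1% in dusk, 37.5% in noon, 37.2% in midnight.
- In dawn at 15.0 h, partner's half-life by the second substrate is 0.14 h, shorter than the 0.619 h relaxation half-life of the first step, both ways together, and both are far below the asked time. The free share read in dawn is 75.5% at 10.0 h, above my 71.4%, and 70.2% at 15.0 h, beside it.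
- Take dawn with 1.1 M of starting material: my partner level holds no starting material term, so I keep the free share at 71.4%, and the same integral gives 73.6% homo dimer. The run of that flask gives 78.3%.

The numbers are made up; the rest is arithmetic.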